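## Retrosynthetic overview

1. Irisoquin-C ⇒ 2-methoxy-6-nonadecyl-1,4-benzoquinone: the C2–OH is added last by Thiele–Winter acetoxylation, deacetylation and autoxidation, as in sorgoleone-type pathways.
2. Methoxyquinone ⇒ 3-methoxy-5-nonadecylphenol (the mono-O-methyl alkylresorcinol) by para C–H oxidation.
3. Arene ring ⇒ open-chain tetraketide (C20 fatty starter plus three acetate units, as its 3-O-methyl enol ether): C2→C7 aldol condensation, aromatisation and loss of C1 as CO2, the folding used by alkylresorcinol synthase. No bond is made to a preformed benzene ring.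
4. Tetraketide ⇒ its lactone-masked form, a 6-(2-oxoalkyl)-4-methoxypyranone ⇒ 4-methoxy-6-methyl-2H-pyran-2-one (a triketide lactone that already carries the OMe) + methyl icosanoate, by C-acylation.
5. Ring order: the carbocycle is the only ring of the target and is formed once, in step 2, in the same flask in which the pyranone ring of the precursor is opened.

Assumption: the SMILES is read as 2-hydroxy-5-methoxy-3-nonadecyl-1,4-benzoquinone (C26H44O4), which has no stereocentre and no stereogenic double bond, so no stereocontrol is needed.

## Route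

Step 1
Reactants: 1 4-methoxy-6-methyl-2H-pyran-2-one; 2 methyl icosanoate (methyl arachidate)
Product: 4 4-methoxy-6-(2-oxohenicosyl)-2H-pyran-2-one, via 6-(lithiomethyl)-4-methoxy-2H-pyran-2-one 3 (not isolated)
Conditions: 1 (2.2 equiv), LiN(iPr)2 (2.2 equiv), THF, −78 °C; then 2 (1.0 equiv), −78 → 0 °C; 1 M HCl
Reagents that add atoms: none
Why: LiN(iPr)2 removes a proton from the C6 methyl group (the kinetic, vinylogous site of the pyranone) and anion 3 undergoes a crossed Claisen condensation with ester 2, the second equivalent of 3 deprotonating the more acidic β-keto product so that it is not attacked again (excess 1 is recovered); no stereocentre is formed.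

Step 2
Reactants: 4 4-methoxy-6-(2-oxohenicosyl)-2H-pyran-2-one
Product: 7 3-methoxy-5-nonadecylphenol, via (2E)-3-methoxy-5,7-dioxohexacos-2-enoic acid 5 (not isolated), via 4-hydroxy-2-methoxy-6-nonadecylbenzoic acid 6 (not isolated)
Conditions: 2 M KOH (aq.), 1,4-dioxane, 80 °C, N2; then 6 M HCl (pH 1), 100 °C
Reagents that add atoms: none
Why: Hydroxide opens the lactone at the acyl carbon (its oxygen later leaves in the CO2) to unmask tetraketide 5, whose dienolate attacks the C7 ketone through C2 in an intramolecular vinylogous aldol condensation (a biogenetic-type pyrone-to-resorcylate conversion with the C2–C7 folding of alkylresorcinol synthase), dehydration and enolisation give 6, and hot acid then protodecarboxylates this ortho/para-oxygenated 2,6-disubstituted benzoic acid by ipso protonation, as orsellinic-type acids do; the free carboxylate cannot undergo the competing Claisen closure and no stereocentre is formed.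

Step 3
Reactants: 7 3-methoxy-5-nonadecylphenol
Product: 8 2-methoxy-6-nonadecylcyclohexa-2,5-diene-1,4-dione (2-methoxy-6-nonadecyl-1,4-benzoquinone)
Conditions: ON(SO3K)2 (2.5 equiv), aq. KH2PO4, methyltrioctylammonium chloride (cat.), CH2Cl2, rt
Reagents that add atoms: potassium nitrosodisulfonate, [K+].[K+].[O]N(S(=O)(=O)[O-])S(=O)(=O)[O-]
Why: Teuber oxidation, in which one equivalent of ON(SO3K)2 gives the phenoxyl radical and a second delivers oxygen to the free para position (between OMe and alkyl), giving the para-quinone exactly as in the preparation of the pentyl homologue primin; no stereocentre is formed.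

Step 4
Reactants: 8 2-methoxy-6-nonadecylcyclohexa-2,5-diene-1,4-dione
Product: 11 2-hydroxy-5-methoxy-3-nonadecylcyclohexa-2,5-diene-1,4-dione (Irisoquin-C), via 5-methoxy-3-nonadecylbenzene-1,2,4-triyl triacetate 9 (not isolated), via 5-methoxy-3-nonadecylbenzene-1,2,4-triol 10 (not isolated)
Conditions: Ac2O (10 equiv), H2SO4 (cat.), rt; then MeOH, 65 °C, N2; then EtOAc/pH 7 phosphate buffer (KH2PO4/K2HPO4), air, rt
Reagents that add atoms: acetic anhydride, CC(=O)OC(C)=O
Why: Thiele–Winter acetoxylation, in which acid-activated conjugate addition of acetate occurs at C5 (the only free enone β-carbon, since C3 is the electron-rich α-carbon of the vinylogous ester) and enolisation plus acetylation give 9, then acid-catalysed transesterification under N2 frees hydroxyhydroquinone 10, which after neutralisation autoxidises in air to the hydroxyquinone with OH next to the alkyl group and OMe untouched; no stereocentre is formed.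

## Compound list

1 | 4-methoxy-6-methyl-2H-pyran-2-one | CC1=CC(OC)=CC(=O)O1 | starting material
2 | methyl icosanoate (methyl arachidate) | CCCCCCCCCCCCCCCCCCCC(=O)OC | starting material
3 | 6-(lithiomethyl)-4-methoxy-2H-pyran-2-one | [Li]CC1=CC(OC)=CC(=O)O1 | intermediate
4 | 4-methoxy-6-(2-oxohenicosyl)-2H-pyran-2-one | CCCCCCCCCCCCCCCCCCCC(=O)CC1=CC(OC)=CC(=O)O1 | intermediate
5 | (2E)-3-methoxy-5,7-dioxohexacos-2-enoic acid (potassium salt in the flask) | CCCCCCCCCCCCCCCCCCCC(=O)CC(=O)C/C(OC)=C\C(=O)O | intermediate
6 | 4-hydroxy-2-methoxy-6-nonadecylbenzoic acid | CCCCCCCCCCCCCCCCCCCc1cc(O)cc(OC)c1C(=O)O | intermediate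
7 | 3-methoxy-5-nonadecylphenol | CCCCCCCCCCCCCCCCCCCc1cc(O)cc(OC)c1 | intermediate
8 | 2-methoxy-6-nonadecylcyclohexa-2,5-diene-1,4-dione | CCCCCCCCCCCCCCCCCCCC1=CC(=O)C=C(OC)C1=O | intermediate
9 | 5-methoxy-3-nonadecylbenzene-1,2,4-triyl triacetate | CCCCCCCCCCCCCCCCCCCc1c(OC(C)=O)c(OC(C)=O)cc(OC)c1OC(C)=O | intermediate
10 | 5-methoxy-3-nonadecylbenzene-1,2,4-triol | CCCCCCCCCCCCCCCCCCCc1c(O)c(O)cc(OC)c1O | intermediate
11 | 2-hydroxy-5-methoxy-3-nonadecylcyclohexa-2,5-diene-1,4-dione (Irisoquin-C, achiral) | CCCCCCCCCCCCCCCCCCCC1=C(O)C(=O)C=C(OC)C1=O | target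

## Step count and risks

Total step count: 4 (steps 2 and 4 are telescoped one-pot sequences). Longest linear sequence: 4 steps, fully linear from 1 and 2.

Steps most likely to fail, in order of risk:

Step 2. The 1,3-diketone may suffer retro-Claisen cleavage in hot KOH, the enol ether may hydrolyse before ring closure (which would erase the OMe/OH differentiation), or decarboxylation may be incomplete. The fallback sets out from 4 and comes back to the route at 8. Compound 4 is heated with NaOMe in dry MeOH, so that methoxide opens the lactone and the ester-activated C2 closes the aldol ring, and methyl 4-hydroxy-2-methoxy-6-nonadecylbenzoate F1 is isolated. The hindered ester is saponified with KOH in aqueous DMSO at 100 °C to acid 6, now isolated. Instead of protodecarboxylation, 6 is oxidised with ON(SO3K)2 (or PhI(OAc)2 in aqueous MeCN); oxygen is delivered to the carbon para to the hydroxyl group, ipso to the carboxyl group, CO2 is expelled, and quinone 8 forms directly, so phenol 7 and step 3 are bypassed.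

Step 1. Claisen acylation with an enolisable, poorly soluble long-chain ester may stall or give self-condensation. The fallback sets out from 2 and comes back to the route at 4. Ester 2 is reduced with i-Bu2AlH (CH2Cl2, −78 °C) to icosanal F2. The aldehyde is added to anion 3 (generated from 1 as in step 1, 1.1 equiv) in a reliable aldol addition that gives racemic 6-(2-hydroxyhenicosyl)-4-methoxy-2H-pyran-2-one F3. The secondary alcohol is then oxidised with Dess–Martin periodinane (CH2Cl2, rt) to 4.

Step 4. Three stages share one flask; methanolysis may be incomplete, or the product may be O-methylated if air enters before neutralisation. The fallback sets out from 8 and comes back to the route at 11. Nucleophilic epoxidation of the non-methoxylated enone double bond with t-BuOOH/DBU (CH2Cl2, 0 °C) gives the racemic cis-fused epoxide 3-methoxy-1-nonadecyl-7-oxabicyclo[4.1.0]hept-3-ene-2,5-dione F4. Acid (conc. H2SO4 in AcOH at 0 °C, or BF3·OEt2) opens the epoxide at the alkyl-bearing carbon, and loss of the proton from the epoxide CH gives hydroxyquinone 11 in an isomerisation of the epoxyquinone-to-hydroxyquinone type.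

## Further compounds

F1 | step 2 | methyl 4-hydroxy-2-methoxy-6-nonadecylbenzoate | CCCCCCCCCCCCCCCCCCCc1cc(O)cc(OC)c1C(=O)OC
F2 | step 1 | icosanal | CCCCCCCCCCCCCCCCCCCC=O
F3 | step 1 | 6-(2-hydroxyhenicosyl)-4-methoxy-2H-pyran-2-one (racemic) | CCCCCCCCCCCCCCCCCCCC(O)CC1=CC(OC)=CC(=O)O1
F4 | step 4 | 3-methoxy-1-nonadecyl-7-oxabicyclo[4.1.0]hept-3-ene-2,5-dione (racemic cis-fused epoxide; one enantiomer drawn) | CCCCCCCCCCCCCCCCCCC[C@@]12O[C@@H]1C(=O)C=C(OC)C2=O
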